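**Strategy.** Everything rests on detaching both side chains from the cyclopentane ring, at C12–C13 (ring carbon to the E-alkenyl carbon of the lower chain) and at C8–C7. A single three-component coupling rebuilds both bonds: an alkenylzincate made from a (3S,7R)-configured vinyl iodide adds to C12 of (R)-4-silyloxycyclopent-2-enone, and the C8 enolate so formed is alkylated by a Z-allylic iodide. The step exploits the contiguous trans,trans stereotriad C11–C12–C8 of the five-membered ring, in which the C11 silyloxy group relays its configuration to C12 and C12 relays it to C8. The precursors are three separate pieces that share no bond before the step.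

Key step: step 7

Assumption: (R)-6-methyltetrahydro-2H-pyran-2-one (1), methyl 7-hydroxyhept-5-ynoate (9) and (R)-4-(tert-butyldimethylsilyloxy)cyclopent-2-en-1-one (12) are taken as catalogue compounds of high enantiomeric purity where chiral.

Step 1
Reactants: 1 (R)-6-methyltetrahydro-2H-pyran-2-one; 2 ethynyltrimethylsilane
Product: 3 (R)-7-hydroxy-1-(trimethylsilyl)oct-1-yn-3-one
Conditions: 2, n-BuLi, THF, −78 °C; then 1, −78 °C; AcOH quench at −78 °C
Reagents that add atoms: none
Why: Nucleophilic acyl addition of a lithium acetylide to a δ-lactone, in which the tetrahedral lithium hemiketal alkoxide persists at −78 °C and so prevents a second addition; cold acidic quench should release the δ-hydroxy ynone with the C19 stereocenter of 1 untouched.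

Step 2
Reactants: 3 (R)-7-hydroxy-1-(trimethylsilyl)oct-1-yn-3-one
Product: 5 (3S,7R)-oct-1-yne-3,7-diol, via C-silylated ynediol 4 (not isolated)
Conditions: Ru[(S,S)-TsNCH(Ph)CH(Ph)NH](p-cymene) (1 mol %), i-PrOH, rt; then K2CO3, MeOH, rt
Reagents that add atoms: none
Why: Noyori asymmetric transfer hydrogenation of an ynone, in which the (S,S)-configured ruthenium hydride distinguishes the alkynyl from the alkyl flank in its six-membered metal–ligand bifunctional transition state and should set the (S)-carbinol at C15 under catalyst control, independent of the remote C19 center; K2CO3/MeOH then removes the alkynyl silyl group by protodesilylation.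

Step 3
Reactants: 5 (3S,7R)-oct-1-yne-3,7-diol
Product: 6 (3S,7R)-3,7-bis(tert-butyldimethylsilyloxy)oct-1-yne
Conditions: TBSCl, imidazole, DMF, rt
Reagents that add atoms: tert-butyldimethylsilyl chloride (TBSCl), CC(C)(C)[Si](C)(C)Cl
Why: Imidazole-promoted silyl ether formation should silylate both secondary hydroxyls through the N-silylimidazolium species without touching a stereocenter or the terminal alkyne.

Step 4
Reactants: 6 (3S,7R)-3,7-bis(tert-butyldimethylsilyloxy)oct-1-yne
Product: 8 (3S,7R,E)-3,7-bis(tert-butyldimethylsilyloxy)-1-iodooct-1-ene, via alkenylzirconocene chloride 7 (not isolated)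
Conditions: Cp2Zr(H)Cl, THF, rt; then I2, 0 °C
Reagents that add atoms: iodine (I2), II
Why: Schwartz hydrozirconation followed by iodinolysis: syn addition of Zr–H places zirconium on the terminal carbon, away from the C15 silyloxy group, and iodine cleaves the C–Zr bond with retention, so the E vinyl iodide should result.

Step 5
Reactants: 9 methyl 7-hydroxyhept-5-ynoate
Product: 10 methyl (Z)-7-hydroxyhept-5-enoate
Conditions: H2 (1 atm), Pd/CaCO3 poisoned with Pb(OAc)2 (Lindlar catalyst), quinoline, EtOAc, rt
Reagents that add atoms: none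
Why: Lindlar semi-hydrogenation delivers H2 syn on the poisoned palladium surface and should stop at the Z olefin because the alkene is displaced from the surface by alkyne and quinoline.

Step 6
Reactants: 10 methyl (Z)-7-hydroxyhept-5-enoate
Product: 11 methyl (Z)-7-iodohept-5-enoate
Conditions: I2, PPh3, imidazole, CH2Cl2, 0 °C, dark; used at once
Reagents that add atoms: iodine (I2), II
Why: Appel-type iodination, in which iodide displaces the alkoxyphosphonium ion by SN2 at the primary allylic carbon; at 0 °C in the dark the Z geometry should be kept.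

Step 7
Reactants: 8 (3S,7R,E)-3,7-bis(tert-butyldimethylsilyloxy)-1-iodooct-1-ene; 12 (R)-4-(tert-butyldimethylsilyloxy)cyclopent-2-en-1-one; 11 methyl (Z)-7-iodohept-5-enoate
Product: 16 methyl (5Z,13E,15S,19R)-11α,15,19-tris(tert-butyldimethylsilyloxy)-9-oxoprosta-5,13-dien-1-oate, via alkenyllithium 13 (not isolated), via lithium alkenyldimethylzincate 14 (not isolated), via zinc enolate 15 (not isolated)
Conditions: 8, t-BuLi (2 equiv), Et2O, −78 °C; Me2Zn, THF, −78 → 0 °C; 12, THF, −78 °C; then HMPA, 11, −78 → −40 °C; aq NH4Cl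
Reagents that add atoms: none
Why: Iodine–lithium exchange on 8 gives alkenyllithium 13 with retention of the E geometry, Me2Zn turns it into the mixed zincate 14, which transfers its alkenyl ligand (sp2 ligands migrate in preference to methyl) in a 1,4-addition to C12 of enone 12, and the zinc enolate 15, activated by HMPA, is alkylated at C8 by the allylic iodide 11 in an SN2 reaction. The closest known reaction type is the organozinc-mediated three-component coupling of prostaglandin synthesis (tandem conjugate addition–enolate alkylation). No ring is closed; the cyclopentane is taken over intact from 12. The C12 stereocenter is controlled by the C11 silyloxy group, which shields one face of the flat enone so that the alkenyl group enters anti, and the C8 stereocenter is controlled by the new C12 substituent, the electrophile entering anti to it to give the trans,trans array. The step needs alkylation of the regiodefined enolate to outrun proton transfer (enolate equilibration, double alkylation) and β-elimination of the C11 silyloxy group, which the weakly basic zinc enolate at −78 to −40 °C should secure, and it needs SN2 rather than SN2′ attack with the Z olefin kept, which the unhindered primary allylic iodide should secure.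

Step 8
Reactants: 16 methyl (5Z,13E,15S,19R)-11α,15,19-tris(tert-butyldimethylsilyloxy)-9-oxoprosta-5,13-dien-1-oate
Product: 17 methyl (5Z,13E,15S,19R)-9α-hydroxy-11α,15,19-tris(tert-butyldimethylsilyloxy)prosta-5,13-dien-1-oate
Conditions: LiBH(s-Bu)3 (L-Selectride), THF, −78 °C; aq NH4Cl
Reagents that add atoms: none
Why: Diastereoselective ketone reduction by a bulky trialkylborohydride, which should approach the C9 carbonyl from the face opposite the adjacent C8 chain and the C11 silyloxy group and so give the 9α alcohol cis to both, the methyl ester being inert at −78 °C.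

Step 9
Reactants: 17 methyl (5Z,13E,15S,19R)-9α-hydroxy-11α,15,19-tris(tert-butyldimethylsilyloxy)prosta-5,13-dien-1-oate
Product: 19 (5Z,13E,15S,19R)-9α,11α,15,19-tetrahydroxyprosta-5,13-dien-1-oic acid [19(R)-hydroxy prostaglandin F2α], via lithium carboxylate 18 (not isolated)
Conditions: LiOH, THF/H2O, rt; then aq HCl (to ca. 1.5% HCl), rt
Reagents that add atoms: lithium hydroxide (LiOH), [Li+].[OH-]
Why: Ester saponification followed in the same flask by acid-catalysed hydrolysis of the three silyl ethers: hydroxide cleaves the unhindered methyl ester by acyl substitution, and acidification frees the carboxylic acid and hydrolyses the Si–O bonds without touching a stereocenter.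

**Compound list**

1 | (R)-6-methyltetrahydro-2H-pyran-2-one | C[C@@H]1CCCC(=O)O1 | starting material
2 | ethynyltrimethylsilane | C#C[Si](C)(C)C | starting material
3 | (R)-7-hydroxy-1-(trimethylsilyl)oct-1-yn-3-one | C[C@@H](O)CCCC(=O)C#C[Si](C)(C)C | intermediate
4 | (3S,7R)-1-(trimethylsilyl)oct-1-yne-3,7-diol (C-silylated ynediol, not isolated) | C[C@@H](O)CCC[C@H](O)C#C[Si](C)(C)C | intermediate
5 | (3S,7R)-oct-1-yne-3,7-diol | C[C@@H](O)CCC[C@H](O)C#C | intermediate
6 | (3S,7R)-3,7-bis(tert-butyldimethylsilyloxy)oct-1-yne | C[C@@H](O[Si](C)(C)C(C)(C)C)CCC[C@H](O[Si](C)(C)C(C)(C)C)C#C | intermediate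
7 | chloro[(3S,7R,E)-3,7-bis(tert-butyldimethylsilyloxy)oct-1-enyl]zirconocene (not isolated; cyclopentadienyl rings written as σ-bonded) | C[C@@H](O[Si](C)(C)C(C)(C)C)CCC[C@H](O[Si](C)(C)C(C)(C)C)/C=C/[Zr](Cl)(C1C=CC=C1)C1C=CC=C1 | intermediate
8 | (3S,7R,E)-3,7-bis(tert-butyldimethylsilyloxy)-1-iodooct-1-ene | C[C@@H](O[Si](C)(C)C(C)(C)C)CCC[C@H](O[Si](C)(C)C(C)(C)C)/C=C/I | intermediate
9 | methyl 7-hydroxyhept-5-ynoate | COC(=O)CCCC#CCO | starting material
10 | methyl (Z)-7-hydroxyhept-5-enoate | COC(=O)CCC/C=C\CO | intermediate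
11 | methyl (Z)-7-iodohept-5-enoate | COC(=O)CCC/C=C\CI | intermediate
12 | (R)-4-(tert-butyldimethylsilyloxy)cyclopent-2-en-1-one | O=C1C[C@@H](O[Si](C)(C)C(C)(C)C)C=C1 | starting material
13 | [(3S,7R,E)-3,7-bis(tert-butyldimethylsilyloxy)oct-1-enyl]lithium (not isolated) | C[C@@H](O[Si](C)(C)C(C)(C)C)CCC[C@H](O[Si](C)(C)C(C)(C)C)/C=C/[Li] | intermediate
14 | lithium [(3S,7R,E)-3,7-bis(tert-butyldimethylsilyloxy)oct-1-enyl]dimethylzincate (not isolated) | C[C@@H](O[Si](C)(C)C(C)(C)C)CCC[C@H](O[Si](C)(C)C(C)(C)C)/C=C/[Zn-](C)C.[Li+] | intermediate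
15 | lithium dimethylzinc enolate of the (3R,4R)-3-alkenyl-4-silyloxycyclopentanone, C8=C9 enolate with the lower chain on C12 trans to the C11 silyloxy group (not isolated) | C[C@@H](O[Si](C)(C)C(C)(C)C)CCC[C@H](O[Si](C)(C)C(C)(C)C)/C=C/[C@@H]1C=C(O[Zn-](C)C)C[C@H]1O[Si](C)(C)C(C)(C)C.[Li+] | intermediate
16 | methyl (5Z,13E,15S,19R)-11α,15,19-tris(tert-butyldimethylsilyloxy)-9-oxoprosta-5,13-dien-1-oate | C[C@@H](O[Si](C)(C)C(C)(C)C)CCC[C@H](O[Si](C)(C)C(C)(C)C)/C=C/[C@@H]1[C@@H](C/C=C\CCCC(=O)OC)C(=O)C[C@H]1O[Si](C)(C)C(C)(C)C | intermediate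
17 | methyl (5Z,13E,15S,19R)-9α-hydroxy-11α,15,19-tris(tert-butyldimethylsilyloxy)prosta-5,13-dien-1-oate | C[C@@H](O[Si](C)(C)C(C)(C)C)CCC[C@H](O[Si](C)(C)C(C)(C)C)/C=C/[C@@H]1[C@@H](C/C=C\CCCC(=O)OC)[C@@H](O)C[C@H]1O[Si](C)(C)C(C)(C)C | intermediate
18 | lithium (5Z,13E,15S,19R)-9α-hydroxy-11α,15,19-tris(tert-butyldimethylsilyloxy)prosta-5,13-dien-1-oate (not isolated) | C[C@@H](O[Si](C)(C)C(C)(C)C)CCC[C@H](O[Si](C)(C)C(C)(C)C)/C=C/[C@@H]1[C@@H](C/C=C\CCCC(=O)[O-])[C@@H](O)C[C@H]1O[Si](C)(C)C(C)(C)C.[Li+] | intermediate
19 | 19(R)-hydroxy prostaglandin F2α | C[C@@H](O)CCC[C@H](O)/C=C/[C@@H]1[C@@H](C/C=C\CCCC(=O)O)[C@@H](O)C[C@H]1O | target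

**Total step count:** 9 steps.
**Longest linear sequence:** 7 steps (steps 1, 2, 3, 4, 7, 8, 9); steps 5 and 6 form the short branch.

**Steps most likely to fail**

Step 7. Alkylation of the zinc enolate by the allylic iodide may be slower than proton transfer between enolate and product, so that enolate equilibration, β-elimination of the C11 silyloxy group and double alkylation erode the coupling. The fallback changes the electrophile class and moves the creation of the Z olefin behind the coupling. It sets out from 9: Appel-type iodination (I2, PPh3, imidazole, CH2Cl2, 0 °C) would give the more reactive propargylic electrophile methyl 7-iodohept-5-ynoate F1. The same zincate sequence from 8 and 12, with F1 as the trap, would give methyl (13E,15S,19R)-11α,15,19-tris(tert-butyldimethylsilyloxy)-9-oxoprost-13-en-5-ynoate F2. Semi-hydrogenation of F2 (H2, Pd/CaCO3 poisoned with Pb(OAc)2, quinoline), which leaves the E olefin alone, would come back to the route at 16.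

Step 2. The free C19 hydroxyl may hold part of the ynone as its cyclic hemiketal and may bind the ruthenium amide, so that conversion stalls or face discrimination at C15 drops. The fallback uses a stoichiometric chiral borane on the protected ketone. It sets out from 3: TBSCl/imidazole would give (R)-7-(tert-butyldimethylsilyloxy)-1-(trimethylsilyl)oct-1-yn-3-one F3. Midland reduction with (S)-Alpine-Borane (B-isopinocampheyl-9-borabicyclo[3.3.1]nonane from (−)-α-pinene, neat, rt) would give (3S,7R)-7-(tert-butyldimethylsilyloxy)-1-(trimethylsilyl)oct-1-yn-3-ol F4. K2CO3/MeOH would give (3S,7R)-7-(tert-butyldimethylsilyloxy)oct-1-yn-3-ol F5, and TBSCl/imidazole would come back to the route at 6.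

Step 9. During the slow acid cleavage of the hindered C11 silyl ether the allylic C15 position may ionise (epimerisation, allylic transposition), or desilylation may stay incomplete. The fallback separates a fluoride-driven desilylation from the ester cleavage. It sets out from 17: HF·pyridine (THF/pyridine, 0 °C → rt) would give 19(R)-hydroxy prostaglandin F2α methyl ester F6, and enzymatic hydrolysis with an esterase (pig liver esterase, pH 7 phosphate buffer) would come back to the route at 19.

**Further compounds**

F1 | step 7 | methyl 7-iodohept-5-ynoate | COC(=O)CCCC#CCI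
F2 | step 7 | methyl (13E,15S,19R)-11α,15,19-tris(tert-butyldimethylsilyloxy)-9-oxoprost-13-en-5-ynoate | C[C@@H](O[Si](C)(C)C(C)(C)C)CCC[C@H](O[Si](C)(C)C(C)(C)C)/C=C/[C@@H]1[C@@H](CC#CCCCC(=O)OC)C(=O)C[C@H]1O[Si](C)(C)C(C)(C)C
F3 | step 2 | (R)-7-(tert-butyldimethylsilyloxy)-1-(trimethylsilyl)oct-1-yn-3-one | C[C@@H](O[Si](C)(C)C(C)(C)C)CCCC(=O)C#C[Si](C)(C)C
F4 | step 2 | (3S,7R)-7-(tert-butyldimethylsilyloxy)-1-(trimethylsilyl)oct-1-yn-3-ol | C[C@@H](O[Si](C)(C)C(C)(C)C)CCC[C@H](O)C#C[Si](C)(C)C
F5 | step 2 | (3S,7R)-7-(tert-butyldimethylsilyloxy)oct-1-yn-3-ol | C[C@@H](O[Si](C)(C)C(C)(C)C)CCC[C@H](O)C#C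
F6 | step 9 | 19(R)-hydroxy prostaglandin F2α methyl ester | C[C@@H](O)CCC[C@H](O)/C=C/[C@@H]1[C@@H](C/C=C\CCCC(=O)OC)[C@@H](O)C[C@H]1O
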